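(The numbers in the tables were generated by integration from invented constants; scatter was added.)

Open the books on the limiting reagent, and enter each mole of it on the line where it stands when the clock stops.

common to all: starting material 0.50 M (fed, over 30 min)

|  | coupling partner | free catalyst | remark | time |
|---|---|---|---|---|
| gamma | 0.40 M | 5 mM | run made earlier |  |
| alpha | 2.7 M | 5 mM | run made earlier |  |
| violet | 2.00 M | 5.0 mM |  | 1.5 h |
| ochre | 0.800 M | 5.0 mM |  | 1.5 h |
| teal | 0.550 M | 5.0 mM |  | 1.5 h |
| grey | 0.300 M | 5.0 mM |  | 1.5 h |

| run | time / min | target / % | starting material / % |
|---|---|---|---|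
| gamma | 12.0 | 1.4 | 29.2 |
| gamma | 25.0 | 7.1 | 47.6 |
| gamma | 30.0 | 11.3 | 52.4 |
| gamma | 50.0 | 29.1 | 22.2 |
| alpha | 12.0 | 2.0 | 29.7 |
| alpha | 25.0 | 13.2 | 45.9 |
| alpha | 30.0 | 19.9 | 49.8 |
| alpha | 50.0 | 52.1 | 17.8 |

(readings scatter by 0.3 percentage points)

- the flasks by amount of target, in percent of the starting material charged, highest first, at 1.5 h (violet / ochre / teal / grey)
- the amount of target, in percent of the starting material charged of the flask you put first, at 1.5 h
- the amount of target, in percent of the starting material charged of the flask you put last, at 1.5 h

- percentages count the whole charge, also what has not yet gone in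
- a reading or a percentage of target counts all its forms, free or not

Close the alpha run first: at 50.0 min the whole charge has gone in, 17.8 % is still starting material, 52.1 % is target, and 30.1 % stands on a third, unread line, which in the gamma run holds 48.7 %.

Reckon the first line from the fall of starting material after the feed ends, when nothing more enters, and call the result the clearance constant k, the pseudo-first-order constant of its loss:

k = ln(c(starting material) at 30.0 min / c(starting material) at 50.0 min) / interval = 0.0514 min⁻¹

Gamma, with less partner, reads lower, at 0.0429 min⁻¹, so take alpha's value for violet, whose partner charge stands nearer to alpha's than to gamma's. A steady feed followed by first-order loss then leaves, as a share of the charge at 1.5 h: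

left = (1 − exp(−k·feed time)) / (k·feed time) · exp(−k·(time − feed time)) = 2.33 %

So my ledger for violet, where starting material is the limiting reagent, puts 97.7 % on the third line and target together. In grey the partner is the limiting reagent, and at one partner per target 0.300 M against 0.50 M caps target at 60.0 %. Alpha carries more target than gamma at 50.0 min, so I rank the flasks by partner charge, and commit to these two ceilings, violet's being an estimate, and to that order, not to values.

The forecast, calling the loss “nearly first order”, gives violet > ochre > teal > grey, with 88 % (83 % to 92 %) first and 47 % (42 % to 52 %) last, both under my ceilings.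

The flasks give violet > ochre > teal > grey, with 87.6 % for violet and 44.5 % for grey, inside the forecast's ranges.

    starting material + free catalyst → free catalyst + open intermediate (k = 11.0 L mol⁻¹ min⁻¹)
    crystals ⇌ target, rate k2*(cs2 - [target]) while solid is left; crystals form when [target] > cs2 (solubility = 0.320 M, k = 1.70 min⁻¹)
    coupling partner + catalyst intermediate → free catalyst + target (k = 13.0 L mol⁻¹ min⁻¹)
    free catalyst + open intermediate ⇌ catalyst intermediate (K = 2.40 L mol⁻¹, k = 12.0 L mol⁻¹ min⁻¹)

Violet holds 2.19 % of starting material at 1.50 h against the 2.33 % reckoned. Now take its neighbour, the same flask with 0.0013 M of free catalyst: scale k by the catalyst charge, an assumption, since both runs stood at one charge, to 0.0134 min⁻¹, and the same line leaves 36.9 %. That flask holds 36.4 % of starting material, with open intermediate at 38.2 % and target at 25.3 %.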